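## Structural features

Plastochromenol-8 (10) is a 2H-chromene: benzene ring A (C4a, C5, C6, C7, C8, C8a) is fused along C4a–C8a to 2H-pyran ring B (O1, C2, C3=C4). Ring A carries OH at C6, methyls at C7 and C8, O1 at C8a and C4 at C4a, so O1 and the C6 oxygen are para (a hydroquinone mono-ether) and only C5 bears hydrogen. C2 is the only stereocentre (R). It is quaternary and at once tertiary, allylic to the cis C3=C4 olefin and the alkyl end of an aryl ether; it has no neighbouring stereocentre, the other stereo-elements being the seven E trisubstituted olefins of the chain. The C41 chain on C2, together with C2, its methyl, C3 and C4, is the all-E nonaprenyl skeleton of solanesol, C2 being C3 of that alcohol. Fragile points: ring B can open reversibly to an achiral ortho-quinone methide (heat, light, acid), which erases C2; the free electron-rich phenol is easily oxidised; the eight chain olefins are sensitive to acids, electrophiles and oxidants. The real difficulty is the O1–C8a bond (a tertiary allylic oxygen on an electron-rich, flanked aromatic carbon) beside the C4–C4a bond, both to be made without ionising C2–O1. The key step exploits the para O1/C6–O pattern of ring A: at the oxidation level of a 4-alkoxycyclohexa-2,5-dienone, C8a can be an sp3 spiro carbon carrying both O1 and C4, and the adjacent C4a–H lets C4 move over by a 1,2-shift that re-forms the benzene ring. The atom labels of 10 are used for the corresponding atoms of all intermediates.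

## Logic of the disconnections

10 ⇒ 9. The C4–C4a bond is cut and C4 is placed back on C8a, which turns ring A into a cross-conjugated dienone (C6=O) and ring B into a spiro-2,5-dihydrofuran. The reason is that the ortho-fused chromene then comes from a para-substituted precursor, and no bond at C2 is made or broken. The gain is the removal of every ortho-functionalised arene and of all protecting groups. The demand on the forward step is a 1,2-shift of carbon (not oxygen) to C4a (not C8) under conditions that the chain olefins and the C2–O1 bond survive.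

9 ⇒ 8. The O1–C8a bond is cut to give a para-alkenylphenol whose tertiary hydroxyl is held over C8a by a Z olefin. Cutting here lets the tertiary oxygen attack an oxidised (electrophilic) ring A instead of requiring substitution on an electron-rich arene. The gain is a plain phenol with one side chain. The forward step must oxidise the phenol only, and the hydroxyl must close the five-membered ring at C8a; the configuration at the spiro carbon is irrelevant because it is erased on the way to 10.

8 ⇒ 7 ⇒ 5 + 6. The Z C3=C4 olefin is traced back to an alkyne and the C4–aryl bond is cut. This separates the whole chiral C45 part, as a terminal alkyne, from a simple para-iodophenol. The gain is full convergence onto two fragments. The forward steps must couple in the presence of a free phenol and a free tertiary alcohol, and add one equivalent of hydrogen cis to the alkyne without touching eight trisubstituted olefins.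

5 ⇒ 3 ⇒ 2. The C3≡C4 triple bond is traced back (through the in-flask intermediate 4) to a chloromethyl-oxirane and then to the epoxy alcohol. The tertiary C–O bond of the future C2 is kept throughout; only the secondary C–O bond of the oxirane is sacrificed. The gain is that the quaternary stereocentre becomes a stereocentre of an epoxide. The forward step must eliminate twice without attacking the tertiary centre.

2 ⇒ 1. The oxirane is cut back to the allylic olefin of the commercial all-E nonaprenol. The hydroxyl group singles out one olefin among nine and allows reagent control of the face. The gain is that the whole carbon chain, all seven E olefins and C2 come from one starting material. The forward step must give the (2R,3R) epoxide, since the oxirane C3 becomes C2 of 10 with unchanged spatial arrangement and unchanged priority order.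

## Other disconnections considered

Alternative 1: Cut O1–C2 in the retro-electrocyclic sense (the route that comes to mind first). Forward, 2,3-dimethylhydroquinone would be alkylated with 1 and oxidised to plastoquinone-9 A1; base-induced tautomerisation to the ortho-quinone methide A2 and oxa-6π closure would form ring B. The ground against it is mechanistic: A2 is planar and achiral, the two disrotatory closures are enantiomeric, and C2 becomes stereogenic in a unimolecular pericyclic event with no site for a chiral reagent. The route can therefore only give the racemate and needs a resolution. The chosen plan fixes C2 by reagent control before ring B exists and never passes through an ortho-quinone methide.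

Alternative 2: Cut the C3=C4 olefin. The forward key step would be ring-closing metathesis (second-generation Grubbs catalyst) of the diene A3, the aryl ether of a tertiary vinyl carbinol with an ortho-vinyl group. Two structural grounds speak against it. The alkylidene formed at C3 lies five atoms from the first chain olefin C3'=C4', so closure of a cyclopentene with excision of the C35 tail competes directly with closure of ring B. A3 itself also requires arylation of a tertiary allylic alkoxide by an electron-rich arene, which is the very bond the chosen plan makes by oxidative dearomatisation.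

Alternative 3: Cut C8a–C4a and C5–C6, that is, build ring A last from a 1,2-diazine. The C2 alkoxide of a (Z)-enynol would displace chloride from 3,6-dichloro-4,5-dimethylpyridazine (an easy substitution on an electron-poor ring) and, after methoxide exchange, give A4. An intramolecular inverse-demand Diels–Alder reaction with loss of N2 would form ring A and ring B together as the methyl ether A5. The ground against it is thermal: a pyridazine carrying two alkoxy donors and an unactivated alkyne is expected to need prolonged heating well above 150 °C. At such temperatures A5 would open and reclose through its ortho-quinone methide (loss of C2 configuration) and the tertiary allylic heteroaryl ether could eliminate. The (Z)-enynol and a final O-demethylation next to a polyene add further steps. The chosen key step runs below −40 °C.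

Key step: step 7

Remark: solanesol (all-E), D-(−)-diethyl tartrate and 4-iodo-2,3-dimethylphenol are taken as commercial; Pol stands for the chain (3E,7E,11E,15E,19E,23E,27E)-4,8,12,16,20,24,28,32-octamethyltritriaconta-3,7,11,15,19,23,27,31-octaen-1-yl (C41H67); 9 is formed and used as both epimers at the spiro carbon.

## Route

Step 1
Reactants: 1 solanesol (all-E nonaprenol)
Product: 2 [(2R,3R)-3-methyl-3-Pol-oxiran-2-yl]methanol ((2R,3R)-2,3-epoxysolanesol)
Conditions: Ti(OiPr)4 (10 mol%), D-(−)-diethyl tartrate (12 mol%), t-BuOOH (2 equiv, anhydrous), 4 Å MS, CH2Cl2, −20 °C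
Reagents that add atoms: tert-butyl hydroperoxide, CC(C)(C)OO
Why: Sharpless asymmetric epoxidation; the titanium tartrate complex binds the allylic hydroxyl, so only the C2=C3 olefin of the nine reacts, and D-(−)-tartrate should deliver the (2R,3R) oxirane from this E trisubstituted allylic alcohol (the mirror image of the (2S,3S) outcome of the L-(+)-tartrate series), which sets the future C2.

Step 2
Reactants: 2 (2R,3R)-2,3-epoxysolanesol
Product: 3 (2S,3R)-2-(chloromethyl)-3-methyl-3-Pol-oxirane
Conditions: PPh3 (1.5 equiv), CCl4, NaHCO3 (cat.), reflux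
Reagents that add atoms: carbon tetrachloride, ClC(Cl)(Cl)Cl
Why: Appel chlorination of the primary alcohol under buffered, neutral conditions that leave the oxirane and the olefins alone; no stereocentre is touched (the descriptor of the oxirane CH changes to S only because CH2Cl outranks the ring carbon).

Step 3
Reactants: 3 (2S,3R)-2-(chloromethyl)-3-methyl-3-Pol-oxirane
Product: 5 (2R)-2-Pol-but-3-yn-2-ol, via lithium chloroalkenyl alkoxide 4 (not isolated)
Conditions: n-BuLi (3.3 equiv), THF, −78 → −30 °C; then aq NH4Cl
Reagents that add atoms: none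
Why: Base-induced double elimination of a 2,3-epoxy chloride: lithiation alpha to chlorine opens the oxirane at the secondary C–O bond to 4, a second dehydrochlorination gives the alkyne and the third equivalent holds it as the acetylide; the tertiary C–O bond is never broken, so the configuration of step 1 is carried into the carbinol carbon (R).

Step 4
Reactants: 5 (2R)-2-Pol-but-3-yn-2-ol; 6 4-iodo-2,3-dimethylphenol
Product: 7 4-[(3R)-3-hydroxy-3-Pol-but-1-yn-1-yl]-2,3-dimethylphenol
Conditions: PdCl2(PPh3)2 (3 mol%), CuI (5 mol%), Et3N, THF, degassed, 25–40 °C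
Reagents that add atoms: none
Why: Sonogashira coupling; tertiary propargylic alcohols are reliable partners, the aryl iodide reacts under mild conditions with the phenol left free, and exclusion of oxygen suppresses alkyne homocoupling.

Step 5
Reactants: 7 4-[(3R)-3-hydroxy-3-Pol-but-1-yn-1-yl]-2,3-dimethylphenol
Product: 8 4-[(1Z,3R)-3-hydroxy-3-Pol-but-1-en-1-yl]-2,3-dimethylphenol
Conditions: H2 (1 atm, stopped after 1 equiv), Pd/CaCO3 poisoned with Pb(OAc)2 (Lindlar catalyst), quinoline, EtOAc–hexane, 20 °C, dark
Reagents that add atoms: none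
Why: Lindlar semi-hydrogenation; syn delivery of hydrogen to the alkyne gives the Z olefin, while the isolated trisubstituted chain olefins are not reduced on the poisoned catalyst; the product is kept free of acid (it is a vinylogous para-hydroxybenzylic alcohol).

Step 6
Reactants: 8 4-[(1Z,3R)-3-hydroxy-3-Pol-but-1-en-1-yl]-2,3-dimethylphenol
Product: 9 (2R,5RS)-2,6,7-trimethyl-2-Pol-1-oxaspiro[4.5]deca-3,6,9-trien-8-one
Conditions: PhI(OAc)2 (1.05 equiv), NaHCO3 (solid, 3 equiv), CH2Cl2, −20 → 0 °C, argon, dark
Reagents that add atoms: none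
Why: Oxidative dearomatising spiro-etherification with a trivalent iodine reagent: the phenol exchanges onto iodine, loss of iodobenzene leaves a phenoxenium-type cation, and the tertiary hydroxyl, held above C8a by the twisted Z olefin, closes the five-membered ring at the para carbon (5-exo attack on the ring carbon); the new spiro centre is not controlled and need not be, since step 7 erases it, and C2 is untouched.

Step 7
Reactants: 9 (2R,5RS)-2,6,7-trimethyl-2-Pol-1-oxaspiro[4.5]deca-3,6,9-trien-8-one
Product: 10 (2R)-2,7,8-trimethyl-2-Pol-2H-chromen-6-ol (plastochromenol-8)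
Conditions: BF3·OEt2 (20 mol%), CH2Cl2, −78 → −40 °C, argon, dark; then Et3N, aq NaHCO3
Reagents that add atoms: none
Why: Dienone–phenol rearrangement of a quinol ether; the closest known reaction type is the acid-promoted 1,2-shift of 4,4-disubstituted cyclohexa-2,5-dienones, including ring expansion of spiro-dienones. BF3 binds the dienone oxygen at C6 and turns ring A into an oxy-pentadienyl cation with positive charge on C8 and C4a, the two neighbours of the spiro carbon C8a. The alkenyl carbon C4, the best migrating group on C8a, shifts to C4a; carbon and not oxygen migrates because the shift leaves C8a as an oxocarbenium ion stabilised by O1. Loss of the proton from C4a restores the benzene ring irreversibly, whereas a shift to the methyl-bearing C8 gives a cation that cannot lose a proton and can only return, so the regiochemistry corrects itself. Ring B is closed by ring expansion of the five-membered 2,5-dihydrofuran (a 1,2-shift, not a Baldwin-type closure) and ring A by re-aromatisation. No stereocentre is created: none of the four bonds of C2 is touched, so R is kept, and the spiro centre disappears, so both epimers of 9 give 10. The selectivities needed are C- over O-migration and rearrangement over ionisation of C2–O1 or protonation of the chain olefins; they rest on the push from O1, a substoichiometric Lewis acid bound at the most basic site, low temperature and a basic quench.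

## Compound list

1 | solanesol, (2E,6E,10E,14E,18E,22E,26E,30E)-3,7,11,15,19,23,27,31,35-nonamethylhexatriaconta-2,6,10,14,18,22,26,30,34-nonaen-1-ol | CC(C)=CCC/C(C)=C/CC/C(C)=C/CC/C(C)=C/CC/C(C)=C/CC/C(C)=C/CC/C(C)=C/CC/C(C)=C/CC/C(C)=C/CO | starting material

2 | [(2R,3R)-3-methyl-3-Pol-oxiran-2-yl]methanol | CC(C)=CCC/C(C)=C/CC/C(C)=C/CC/C(C)=C/CC/C(C)=C/CC/C(C)=C/CC/C(C)=C/CC/C(C)=C/CC[C@@]1(C)O[C@@H]1CO | intermediate

3 | (2S,3R)-2-(chloromethyl)-3-methyl-3-Pol-oxirane | CC(C)=CCC/C(C)=C/CC/C(C)=C/CC/C(C)=C/CC/C(C)=C/CC/C(C)=C/CC/C(C)=C/CC/C(C)=C/CC[C@@]1(C)O[C@@H]1CCl | intermediate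

4 | lithium (2R)-4-chloro-2-Pol-but-3-en-2-olate (either olefin geometry; both go on) | CC(C)=CCC/C(C)=C/CC/C(C)=C/CC/C(C)=C/CC/C(C)=C/CC/C(C)=C/CC/C(C)=C/CC/C(C)=C/CC[C@@](C)([O-])C=CCl.[Li+] | intermediate (not isolated)

5 | (2R)-2-Pol-but-3-yn-2-ol, (3R,6E,10E,14E,18E,22E,26E,30E)-3,7,11,15,19,23,27,31,35-nonamethylhexatriaconta-6,10,14,18,22,26,30,34-octaen-1-yn-3-ol | CC(C)=CCC/C(C)=C/CC/C(C)=C/CC/C(C)=C/CC/C(C)=C/CC/C(C)=C/CC/C(C)=C/CC/C(C)=C/CC[C@@](C)(O)C#C | intermediate

6 | 4-iodo-2,3-dimethylphenol | Cc1c(O)ccc(I)c1C | starting material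

7 | 4-[(3R)-3-hydroxy-3-Pol-but-1-yn-1-yl]-2,3-dimethylphenol | CC(C)=CCC/C(C)=C/CC/C(C)=C/CC/C(C)=C/CC/C(C)=C/CC/C(C)=C/CC/C(C)=C/CC/C(C)=C/CC[C@@](C)(O)C#Cc1ccc(O)c(C)c1C | intermediate

8 | 4-[(1Z,3R)-3-hydroxy-3-Pol-but-1-en-1-yl]-2,3-dimethylphenol | CC(C)=CCC/C(C)=C/CC/C(C)=C/CC/C(C)=C/CC/C(C)=C/CC/C(C)=C/CC/C(C)=C/CC/C(C)=C/CC[C@@](C)(O)/C=C\c1ccc(O)c(C)c1C | intermediate

9 | (2R,5RS)-2,6,7-trimethyl-2-Pol-1-oxaspiro[4.5]deca-3,6,9-trien-8-one (C2 defined, spiro carbon as both epimers) | CC(C)=CCC/C(C)=C/CC/C(C)=C/CC/C(C)=C/CC/C(C)=C/CC/C(C)=C/CC/C(C)=C/CC/C(C)=C/CC[C@]1(C)C=CC2(O1)C(C)=C(C)C(=O)C=C2 | intermediate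

10 | (2R)-2,7,8-trimethyl-2-Pol-2H-chromen-6-ol, plastochromenol-8 | CC(C)=CCC/C(C)=C/CC/C(C)=C/CC/C(C)=C/CC/C(C)=C/CC/C(C)=C/CC/C(C)=C/CC/C(C)=C/CC[C@]1(C)C=Cc2cc(O)c(C)c(C)c2O1 | target

## Step count and least certain steps

Total step count: 7. Longest linear sequence: 7 steps (1 → 10); 6 enters in step 4. The product should be handled cold, in the dark and under argon.

Step 7 (key step). What may go wrong: loss of configuration through reversible heterolysis of the C2–O1 bond (in 9 or in the product ring) under the Lewis acid; cation- or proton-initiated cyclisation along the polyene; migration of oxygen in place of carbon, or a competing alkyl shift at C2 during the bridged stage of the alkenyl migration. The cause in each case is that the activating acid is not confined to the dienone oxygen.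
Fallback (ring B closed at O1–C8a by C–O cross-coupling; sets out from 5, comes back at 10):
- Commercial 2,3-dimethylhydroquinone would be mono-silylated (i-Pr3SiCl, imidazole) to 2,3-dimethyl-4-[(triisopropylsilyl)oxy]phenol F1.
- Iodination ortho to the free hydroxyl (N-iodosuccinimide) gives 6-iodo-2,3-dimethyl-4-[(triisopropylsilyl)oxy]phenol F2, and triflation (Tf2O, pyridine) gives 2-iodo-5,6-dimethyl-4-[(triisopropylsilyl)oxy]phenyl trifluoromethanesulfonate F3.
- Sonogashira coupling of 5 at the iodide of F3 gives 2-[(3R)-3-hydroxy-3-Pol-but-1-yn-1-yl]-5,6-dimethyl-4-[(triisopropylsilyl)oxy]phenyl trifluoromethanesulfonate F4.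
- Lindlar reduction gives 2-[(1Z,3R)-3-hydroxy-3-Pol-but-1-en-1-yl]-5,6-dimethyl-4-[(triisopropylsilyl)oxy]phenyl trifluoromethanesulfonate F5.
- Intramolecular palladium-catalysed etherification (Pd(OAc)2, 2-(di-tert-butylphosphino)-1,1'-binaphthyl, Cs2CO3, toluene, 60 °C) closes ring B to triisopropyl{[(2R)-2,7,8-trimethyl-2-Pol-2H-chromen-6-yl]oxy}silane F6 without touching a bond at C2.
- Bu4NF at 0 °C releases 10.

Step 6. What may go wrong: interception of the phenoxenium-type cation by acetate or water, or at the olefinic carbon C3, instead of ring closure at C8a; dehydration of the tertiary allylic alcohol towards an extended quinone methide; over-oxidation of the dienone. The cause is the delocalised cation next to an ionisable carbinol.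
Fallback (racemic construction and resolution; sets out from 1, comes back at 10):
- MnO2 oxidation of 1 gives solanesal F7.
- Ortho-chromenylation of 2,3-dimethylhydroquinone with F7 (PhB(OH)2, AcOH, toluene, reflux; condensation followed by electrocyclic closure, both ring positions being equivalent by symmetry) gives 10 together with its enantiomer (2S)-2,7,8-trimethyl-2-Pol-2H-chromen-6-ol F8.
- Preparative chromatography on a chiral stationary phase separates 10 from F8.

Step 5. What may go wrong: over-reduction of the styrenyl olefin, slow uptake at the hindered alkyne, or Z-to-E isomerisation on the catalyst; the conjugated, electron-rich alkyne and its product both bind to palladium.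
Fallback (no alkyne, olefin geometry set by light; sets out from 2, comes back at 8):
- 2 is converted (iodine, PPh3, imidazole) into (2S,3R)-2-(iodomethyl)-3-methyl-3-Pol-oxirane F9.
- Zinc dust in ethanol opens F9 reductively to the tertiary vinyl carbinol (2R)-2-Pol-but-3-en-2-ol F10, with the C–O bond of the future C2 intact.
- A Heck reaction of F10 with 6 (Pd(OAc)2, P(o-tol)3, Et3N, 70 °C) gives 4-[(1E,3R)-3-hydroxy-3-Pol-but-1-en-1-yl]-2,3-dimethylphenol F11.
- Visible-light triplet sensitisation (fac-Ir(ppy)3, ppy = 2-phenylpyridinate, blue light, THF) drives the contra-thermodynamic E-to-Z isomerisation to 8. Its twisted, deconjugated Z-styrene is no longer sensitised, and the isolated chain olefins lie above the sensitiser's triplet energy.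

## Further compounds

F1 | step 7 | 2,3-dimethyl-4-[(triisopropylsilyl)oxy]phenol | CC(C)[Si](Oc1ccc(O)c(C)c1C)(C(C)C)C(C)C

F2 | step 7 | 6-iodo-2,3-dimethyl-4-[(triisopropylsilyl)oxy]phenol | CC(C)[Si](Oc1cc(I)c(O)c(C)c1C)(C(C)C)C(C)C

F3 | step 7 | 2-iodo-5,6-dimethyl-4-[(triisopropylsilyl)oxy]phenyl trifluoromethanesulfonate | CC(C)[Si](Oc1cc(I)c(OS(=O)(=O)C(F)(F)F)c(C)c1C)(C(C)C)C(C)C

F4 | step 7 | 2-[(3R)-3-hydroxy-3-Pol-but-1-yn-1-yl]-5,6-dimethyl-4-[(triisopropylsilyl)oxy]phenyl trifluoromethanesulfonate | CC(C)=CCC/C(C)=C/CC/C(C)=C/CC/C(C)=C/CC/C(C)=C/CC/C(C)=C/CC/C(C)=C/CC/C(C)=C/CC[C@@](C)(O)C#Cc1cc(O[Si](C(C)C)(C(C)C)C(C)C)c(C)c(C)c1OS(=O)(=O)C(F)(F)F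

F5 | step 7 | 2-[(1Z,3R)-3-hydroxy-3-Pol-but-1-en-1-yl]-5,6-dimethyl-4-[(triisopropylsilyl)oxy]phenyl trifluoromethanesulfonate | CC(C)=CCC/C(C)=C/CC/C(C)=C/CC/C(C)=C/CC/C(C)=C/CC/C(C)=C/CC/C(C)=C/CC/C(C)=C/CC[C@@](C)(O)/C=C\c1cc(O[Si](C(C)C)(C(C)C)C(C)C)c(C)c(C)c1OS(=O)(=O)C(F)(F)F

F6 | step 7 | triisopropyl{[(2R)-2,7,8-trimethyl-2-Pol-2H-chromen-6-yl]oxy}silane | CC(C)=CCC/C(C)=C/CC/C(C)=C/CC/C(C)=C/CC/C(C)=C/CC/C(C)=C/CC/C(C)=C/CC/C(C)=C/CC[C@]1(C)C=Cc2cc(O[Si](C(C)C)(C(C)C)C(C)C)c(C)c(C)c2O1

F7 | step 6 | solanesal, (2E,6E,10E,14E,18E,22E,26E,30E)-3,7,11,15,19,23,27,31,35-nonamethylhexatriaconta-2,6,10,14,18,22,26,30,34-nonaenal | CC(C)=CCC/C(C)=C/CC/C(C)=C/CC/C(C)=C/CC/C(C)=C/CC/C(C)=C/CC/C(C)=C/CC/C(C)=C/CC/C(C)=C/C=O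

F8 | step 6 | (2S)-2,7,8-trimethyl-2-Pol-2H-chromen-6-ol (enantiomer of 10) | CC(C)=CCC/C(C)=C/CC/C(C)=C/CC/C(C)=C/CC/C(C)=C/CC/C(C)=C/CC/C(C)=C/CC/C(C)=C/CC[C@@]1(C)C=Cc2cc(O)c(C)c(C)c2O1

F9 | step 5 | (2S,3R)-2-(iodomethyl)-3-methyl-3-Pol-oxirane | CC(C)=CCC/C(C)=C/CC/C(C)=C/CC/C(C)=C/CC/C(C)=C/CC/C(C)=C/CC/C(C)=C/CC/C(C)=C/CC[C@@]1(C)O[C@@H]1CI

F10 | step 5 | (2R)-2-Pol-but-3-en-2-ol | CC(C)=CCC/C(C)=C/CC/C(C)=C/CC/C(C)=C/CC/C(C)=C/CC/C(C)=C/CC/C(C)=C/CC/C(C)=C/CC[C@@](C)(O)C=C

F11 | step 5 | 4-[(1E,3R)-3-hydroxy-3-Pol-but-1-en-1-yl]-2,3-dimethylphenol | CC(C)=CCC/C(C)=C/CC/C(C)=C/CC/C(C)=C/CC/C(C)=C/CC/C(C)=C/CC/C(C)=C/CC/C(C)=C/CC[C@@](C)(O)/C=C/c1ccc(O)c(C)c1C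

A1 | alternative 1 | plastoquinone-9, 2,3-dimethyl-5-[(2E,6E,10E,14E,18E,22E,26E,30E)-3,7,11,15,19,23,27,31,35-nonamethylhexatriaconta-2,6,10,14,18,22,26,30,34-nonaen-1-yl]cyclohexa-2,5-diene-1,4-dione | CC(C)=CCC/C(C)=C/CC/C(C)=C/CC/C(C)=C/CC/C(C)=C/CC/C(C)=C/CC/C(C)=C/CC/C(C)=C/CC/C(C)=C/CC1=CC(=O)C(C)=C(C)C1=O

A2 | alternative 1 | ortho-quinone methide tautomer of A1, 4-hydroxy-2,3-dimethyl-6-[(2E)-3-methyl-3-Pol-prop-2-en-1-ylidene]cyclohexa-2,4-dien-1-one | CC(C)=CCC/C(C)=C/CC/C(C)=C/CC/C(C)=C/CC/C(C)=C/CC/C(C)=C/CC/C(C)=C/CC/C(C)=C/CC/C(C)=C/C=C1/C=C(O)C(C)=C(C)C1=O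

A3 | alternative 2 | 5-ethenyl-2,3-dimethyl-4-{[(2R)-2-Pol-but-3-en-2-yl]oxy}phenol | CC(C)=CCC/C(C)=C/CC/C(C)=C/CC/C(C)=C/CC/C(C)=C/CC/C(C)=C/CC/C(C)=C/CC/C(C)=C/CC[C@](C)(C=C)Oc1c(C=C)cc(O)c(C)c1C

A4 | alternative 3 | 3-methoxy-4,5-dimethyl-6-{[(2R,3Z)-2-Pol-hex-3-en-5-yn-2-yl]oxy}pyridazine | CC(C)=CCC/C(C)=C/CC/C(C)=C/CC/C(C)=C/CC/C(C)=C/CC/C(C)=C/CC/C(C)=C/CC/C(C)=C/CC[C@](C)(/C=C\C#C)Oc1nnc(OC)c(C)c1C

A5 | alternative 3 | (2R)-6-methoxy-2,7,8-trimethyl-2-Pol-2H-chromene | CC(C)=CCC/C(C)=C/CC/C(C)=C/CC/C(C)=C/CC/C(C)=C/CC/C(C)=C/CC/C(C)=C/CC/C(C)=C/CC[C@]1(C)C=Cc2cc(OC)c(C)c(C)c2O1
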